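Assumption: compound 2 is commercial silyl-protected acetylene (the silyl group is a protecting group, removed in step 2). The sense of induction of the chiral ligands in steps 1 and 7 is taken as written; the ligand antipode is used if it proves opposite.

**Retrosynthetic overview** (germacrane atom numbering; furanone = ring A, butenolide = ring B, ten-membered carbocycle = ring C)
1. Ring order: A is built by the key step, B is bought preformed (14), C is closed last; the C8 ester is attached before ring closure.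
2. The C13 acetoxymethyl group is installed last by Stille coupling at a C11 bromide, because an α-acetoxymethyl butenolide would lose acetate during the enolisation that closes ring C.
3. Ring C: C5=C6 by intramolecular vinylogous aldol condensation of the butenolide γ-carbon onto a C5 aldehyde; C7–C8 by asymmetric Nozaki–Hiyama–Kishi coupling.
4. Ring A and the quaternary C4: gold-catalysed heterocyclisation/1,2-alkenyl shift of an α-hydroxy-α-alkynyl methyl ketone, whose carbinol centre comes from (S)-lactamide by chelate-controlled Grignard addition.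
5. C10: rhodium-catalysed asymmetric conjugate alkynylation of crotonaldehyde.

**Route**

Step 1
Reactants: 1 (E)-but-2-enal; 2 ethynyltri(propan-2-yl)silane
Product: 4 [(3S)-5,5-dimethoxy-3-methylpent-1-yn-1-yl]tri(propan-2-yl)silane, via silyl ynal 3 (not isolated)
Conditions: [Rh(OAc)(C2H4)2]2 (2.5 mol %), (R)-DTBM-SEGPHOS (6 mol %), MeOH, 40 °C; then HC(OMe)3, PPTS (cat.), 23 °C
Reagents that add atoms: trimethyl orthoformate, COC(OC)OC; methanol, CO
Why: Rhodium-catalysed asymmetric conjugate alkynylation of an enal (the bulky silyl group suppresses alkyne dimerisation) sets C10 by catalyst control, and acetalisation in the same flask masks the aldehyde for the acetylide chemistry.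

Step 2
Reactants: 4 [(3S)-5,5-dimethoxy-3-methylpent-1-yn-1-yl]tri(propan-2-yl)silane
Product: 5 (3S)-5,5-dimethoxy-3-methylpent-1-yne
Conditions: n-Bu4NF, THF, 0 → 23 °C
Reagents that add atoms: none
Why: Fluoride-mediated protodesilylation of a silylalkyne; the acetal and the non-epimerisable propargylic centre are untouched.

Step 3
Reactants: 5 (3S)-5,5-dimethoxy-3-methylpent-1-yne; 6 (2S)-2-hydroxy-N,N-dimethylpropanamide
Product: 8 (2S,6S)-2-hydroxy-8,8-dimethoxy-6-methyloct-4-yn-3-one, via lithium acetylide 7 (not isolated)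
Conditions: 5 (2.2 equiv), n-BuLi (2.1 equiv), THF, −78 °C; then 6, −78 → 0 °C; aq. NH4Cl
Reagents that add atoms: none
Why: Acylation of a lithium acetylide by a tertiary amide, where the chelated tetrahedral intermediate prevents over-addition and the lactate centre is retained; the second equivalent of acetylide only deprotonates the hydroxyl and returns 5 on quench.

Step 4
Reactants: 8 (2S,6S)-2-hydroxy-8,8-dimethoxy-6-methyloct-4-yn-3-one; 9 (2-methylprop-1-en-1-yl)magnesium bromide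
Product: 10 (2S,3R,6S)-8,8-dimethoxy-6-methyl-3-(2-methylprop-1-en-1-yl)oct-4-yne-2,3-diol
Conditions: 9 (2.5 equiv), THF/CH2Cl2, −78 → −40 °C (8 added to the Grignard reagent); pH 7 buffer
Reagents that add atoms: none
Why: Cram-chelate-controlled Grignard 1,2-addition to an α-hydroxy ketone: magnesium bridges alkoxide and carbonyl and the alkenyl group enters anti to the lactate methyl, setting the (3R)-carbinol.

Step 5
Reactants: 10 (2S,3R,6S)-8,8-dimethoxy-6-methyl-3-(2-methylprop-1-en-1-yl)oct-4-yne-2,3-diol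
Product: 11 (3R,6S)-3-hydroxy-8,8-dimethoxy-6-methyl-3-(2-methylprop-1-en-1-yl)oct-4-yn-2-one
Conditions: Dess–Martin periodinane, NaHCO3, CH2Cl2, 0 → 23 °C
Reagents that add atoms: none
Why: Dess–Martin oxidation of the only secondary alcohol; the tertiary carbinol cannot oxidise and buffering avoids ionisation or glycol cleavage.

Step 6
Reactants: 11 (3R,6S)-3-hydroxy-8,8-dimethoxy-6-methyl-3-(2-methylprop-1-en-1-yl)oct-4-yn-2-one
Product: 13 (3S)-3-[(5S)-5-methyl-5-(2-methylprop-1-en-1-yl)-4-oxo-4,5-dihydrofuran-2-yl]butanal, via furanone dimethyl acetal 12 (not isolated)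
Conditions: Ph3PAuNTf2 (5 mol %), CH2Cl2, 0 → 23 °C; then THF, 1 M HCl, 23 °C
Reagents that add atoms: water, O
Why: Proposed new method: the carbophilic monovalent gold catalyst activates the alkyne, the acetyl oxygen closes 5-endo onto it to give a planar 3-hydroxy-3H-furanium ion, and the alkenyl group on the carbinol carbon shifts suprafacially to the adjacent oxocarbenium carbon (semipinacol-type 1,2-shift of the skeleton), so the (R)-carbinol is relayed to the (S)-quaternary C4 before protodeauration and acetal hydrolysis in the same flask; the closest known reaction type is the AuCl3- or PtCl2-catalysed heterocyclisation/1,2-alkyl migration of 2-hydroxy-2-alkynyl ketones to 3(2H)-furanones, which to my knowledge has not been shown with a migrating alkenyl group or with chirality transfer from an enantioenriched acyclic carbinol.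

Step 7
Reactants: 13 (3S)-3-[(5S)-5-methyl-5-(2-methylprop-1-en-1-yl)-4-oxo-4,5-dihydrofuran-2-yl]butanal; 14 3,4-dibromofuran-2(5H)-one
Product: 15 3-bromo-4-{(1S,3S)-1-hydroxy-3-[(5S)-5-methyl-5-(2-methylprop-1-en-1-yl)-4-oxo-4,5-dihydrofuran-2-yl]butyl}furan-2(5H)-one
Conditions: CrCl2 (3.5 equiv), NiCl2 (5 mol %), (R)-N-[2-(4-isopropyl-4,5-dihydrooxazol-2-yl)-6-methylphenyl]methanesulfonamide (3.8 equiv), Et3N (3.8 equiv), THF, 23 °C
Reagents that add atoms: none
Why: Nozaki–Hiyama–Kishi coupling: nickel inserts into the more electrophilic C4–Br bond of 14, the alkenylchromium adds only to the aldehyde (ketone, enol ether and C3–Br tolerated), and the sulfonamide-bound chromium sets C8 (S) by reagent control.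

Step 8
Reactants: 16 4-methylfuran-2(5H)-one
Product: 19 (2Z)-4-[(tert-butyldimethylsilyl)oxy]-3-methylbut-2-enoic acid, via potassium hydroxy enoate 17 (not isolated), via bis-silyl derivative 18 (not isolated)
Conditions: KOH, MeOH/H2O, 23 °C, evaporate; TBSCl, imidazole, DMF, 23 °C; then THF/H2O/AcOH, 0 °C
Reagents that add atoms: potassium hydroxide, [K+].[OH-]; tert-butyldimethylsilyl chloride, CC(C)(C)[Si](C)(C)Cl
Why: Lactone saponification keeps the Z geometry fixed by the ring, and persilylation followed by selective hydrolysis of the labile silyl ester leaves the O-silylated acid, which can no longer relactonise.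

Step 9
Reactants: 15 3-bromo-4-{(1S,3S)-1-hydroxy-3-[(5S)-5-methyl-5-(2-methylprop-1-en-1-yl)-4-oxo-4,5-dihydrofuran-2-yl]butyl}furan-2(5H)-one; 19 (2Z)-4-[(tert-butyldimethylsilyl)oxy]-3-methylbut-2-enoic acid
Product: 20 (1S,3S)-1-(4-bromo-5-oxo-2,5-dihydrofuran-3-yl)-3-[(5S)-5-methyl-5-(2-methylprop-1-en-1-yl)-4-oxo-4,5-dihydrofuran-2-yl]butyl (2Z)-4-[(tert-butyldimethylsilyl)oxy]-3-methylbut-2-enoate
Conditions: 2-methyl-6-nitrobenzoic anhydride, Et3N, DMAP (cat.), CH2Cl2, 0 → 23 °C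
Reagents that add atoms: none
Why: Shiina mixed-anhydride esterification acylates the hindered allylic alcohol under weakly basic conditions, without Z/E scrambling of the enoate or enolisation of the butenolide.

Step 10
Reactants: 20 (1S,3S)-1-(4-bromo-5-oxo-2,5-dihydrofuran-3-yl)-3-[(5S)-5-methyl-5-(2-methylprop-1-en-1-yl)-4-oxo-4,5-dihydrofuran-2-yl]butyl (2Z)-4-[(tert-butyldimethylsilyl)oxy]-3-methylbut-2-enoate
Product: 21 (1S,3S)-1-(4-bromo-5-oxo-2,5-dihydrofuran-3-yl)-3-[(5S)-5-formyl-5-methyl-4-oxo-4,5-dihydrofuran-2-yl]butyl (2Z)-4-[(tert-butyldimethylsilyl)oxy]-3-methylbut-2-enoate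
Conditions: O3, CH2Cl2, −78 °C (Sudan Red 7B end-point); then PPh3, −78 → 23 °C; used crude
Reagents that add atoms: ozone, [O-][O+]=O
Why: Ozonolysis with a dye end-point: the electron-rich trisubstituted isobutenyl alkene is cleaved much faster than the push–pull furanone alkene, the enoate and the bromobutenolide, unveiling the non-enolisable C5 aldehyde.

Step 11
Reactants: 21 (1S,3S)-1-(4-bromo-5-oxo-2,5-dihydrofuran-3-yl)-3-[(5S)-5-formyl-5-methyl-4-oxo-4,5-dihydrofuran-2-yl]butyl (2Z)-4-[(tert-butyldimethylsilyl)oxy]-3-methylbut-2-enoate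
Product: 24 (4S,5E,8S,10S)-11-bromo-8-{[(2Z)-4-[(tert-butyldimethylsilyl)oxy]-3-methylbut-2-enoyl]oxy}-1,4-epoxy-3-oxo-13-norgermacra-1,5,7(11)-trien-12,6-olide, via silyloxyfuran 22 (not isolated), via silylated aldol macrocycle 23 (not isolated)
Conditions: TBSOTf (1.3 equiv), Et3N (2 equiv), CH2Cl2 (2 mM), −78 → 0 °C; then DBU, 0 °C
Reagents that add atoms: none
Why: Intramolecular vinylogous Mukaiyama aldol of the 2-silyloxyfuran onto the C5 aldehyde, then E1cB loss of silanolate (butenolide ylidenation); the bridged ten-membered ring can only hold C4 and C7 cis across C5=C6, which is the required 5E enol lactone, and bromine at C11 leaves the dienolate no competing leaving group.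

Step 12
Reactants: 24 (4S,5E,8S,10S)-11-bromo-8-{[(2Z)-4-[(tert-butyldimethylsilyl)oxy]-3-methylbut-2-enoyl]oxy}-1,4-epoxy-3-oxo-13-norgermacra-1,5,7(11)-trien-12,6-olide
Product: 26 (4S,5E,8S,10S)-13-acetoxy-8-{[(2Z)-4-[(tert-butyldimethylsilyl)oxy]-3-methylbut-2-enoyl]oxy}-1,4-epoxy-3-oxogermacra-1,5,7(11)-trien-12,6-olide, via hydroxymethyl butenolide 25 (not isolated)
Conditions: Bu3SnCH2OH (1.5 equiv), Pd(PPh3)4 (10 mol %), 1,4-dioxane, 80 °C; then Ac2O, pyridine, DMAP (cat.), 0 °C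
Reagents that add atoms: (tributylstannyl)methanol, CCCC[Sn](CCCC)(CCCC)CO; acetic anhydride, CC(=O)OC(C)=O
Why: Stille (Migita–Kosugi) hydroxymethylation of the α-bromo enoate with zerovalent palladium, then acetylation; coupling the free alcohol first avoids exposing an allylic acetate to the palladium catalyst.

Step 13
Reactants: 26 (4S,5E,8S,10S)-13-acetoxy-8-{[(2Z)-4-[(tert-butyldimethylsilyl)oxy]-3-methylbut-2-enoyl]oxy}-1,4-epoxy-3-oxogermacra-1,5,7(11)-trien-12,6-olide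
Product: 27 (4S,5E,8S,10S)-13-acetoxy-8-{[(2Z)-4-hydroxy-3-methylbut-2-enoyl]oxy}-1,4-epoxy-3-oxogermacra-1,5,7(11)-trien-12,6-olide (CNP0269057.1)
Conditions: HF·pyridine, pyridine, THF, 0 °C; NaHCO3 quench
Reagents that add atoms: none
Why: Buffered fluoride desilylation at 0 °C removes the primary silyl ether without acid- or base-induced lactonisation of the (Z)-4-hydroxy enoate, acyl migration or epimerisation at C8/C10.

**Compound list**
1 | (E)-but-2-enal | C/C=C/C=O | starting material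
2 | ethynyltri(propan-2-yl)silane | C#C[Si](C(C)C)(C(C)C)C(C)C | starting material
3 | (3S)-3-methyl-5-[tri(propan-2-yl)silyl]pent-4-ynal | O=CC[C@H](C)C#C[Si](C(C)C)(C(C)C)C(C)C | intermediate
4 | [(3S)-5,5-dimethoxy-3-methylpent-1-yn-1-yl]tri(propan-2-yl)silane | COC(OC)C[C@H](C)C#C[Si](C(C)C)(C(C)C)C(C)C | intermediate
5 | (3S)-5,5-dimethoxy-3-methylpent-1-yne | COC(OC)C[C@H](C)C#C | intermediate
6 | (2S)-2-hydroxy-N,N-dimethylpropanamide | C[C@H](O)C(=O)N(C)C | starting material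
7 | lithium (3S)-5,5-dimethoxy-3-methylpent-1-yn-1-ide | [Li]C#C[C@@H](C)CC(OC)OC | intermediate
8 | (2S,6S)-2-hydroxy-8,8-dimethoxy-6-methyloct-4-yn-3-one | C[C@H](O)C(=O)C#C[C@@H](C)CC(OC)OC | intermediate
9 | (2-methylprop-1-en-1-yl)magnesium bromide | CC(C)=C[Mg]Br | starting material
10 | (2S,3R,6S)-8,8-dimethoxy-6-methyl-3-(2-methylprop-1-en-1-yl)oct-4-yne-2,3-diol | C[C@H](O)[C@@](O)(C=C(C)C)C#C[C@@H](C)CC(OC)OC | intermediate
11 | (3R,6S)-3-hydroxy-8,8-dimethoxy-6-methyl-3-(2-methylprop-1-en-1-yl)oct-4-yn-2-one | CC(=O)[C@@](O)(C=C(C)C)C#C[C@@H](C)CC(OC)OC | intermediate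
12 | (2S)-5-[(2S)-4,4-dimethoxybutan-2-yl]-2-methyl-2-(2-methylprop-1-en-1-yl)furan-3(2H)-one | CC(C)=C[C@]1(C)OC(=CC1=O)[C@@H](C)CC(OC)OC | intermediate
13 | (3S)-3-[(5S)-5-methyl-5-(2-methylprop-1-en-1-yl)-4-oxo-4,5-dihydrofuran-2-yl]butanal | CC(C)=C[C@]1(C)OC(=CC1=O)[C@@H](C)CC=O | intermediate
14 | 3,4-dibromofuran-2(5H)-one | O=C1OCC(Br)=C1Br | starting material
15 | 3-bromo-4-{(1S,3S)-1-hydroxy-3-[(5S)-5-methyl-5-(2-methylprop-1-en-1-yl)-4-oxo-4,5-dihydrofuran-2-yl]butyl}furan-2(5H)-one | CC(C)=C[C@]1(C)OC(=CC1=O)[C@@H](C)C[C@H](O)C2=C(Br)C(=O)OC2 | intermediate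
16 | 4-methylfuran-2(5H)-one | CC1=CC(=O)OC1 | starting material
17 | potassium (2Z)-4-hydroxy-3-methylbut-2-enoate | [K+].[O-]C(=O)/C=C(/C)CO | intermediate
18 | tert-butyldimethylsilyl (2Z)-4-[(tert-butyldimethylsilyl)oxy]-3-methylbut-2-enoate | CC(C)(C)[Si](C)(C)OC(=O)/C=C(/C)CO[Si](C)(C)C(C)(C)C | intermediate
19 | (2Z)-4-[(tert-butyldimethylsilyl)oxy]-3-methylbut-2-enoic acid | OC(=O)/C=C(/C)CO[Si](C)(C)C(C)(C)C | intermediate
20 | (1S,3S)-1-(4-bromo-5-oxo-2,5-dihydrofuran-3-yl)-3-[(5S)-5-methyl-5-(2-methylprop-1-en-1-yl)-4-oxo-4,5-dihydrofuran-2-yl]butyl (2Z)-4-[(tert-butyldimethylsilyl)oxy]-3-methylbut-2-enoate | CC(C)=C[C@]1(C)OC(=CC1=O)[C@@H](C)C[C@H](OC(=O)/C=C(/C)CO[Si](C)(C)C(C)(C)C)C2=C(Br)C(=O)OC2 | intermediate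
21 | (1S,3S)-1-(4-bromo-5-oxo-2,5-dihydrofuran-3-yl)-3-[(5S)-5-formyl-5-methyl-4-oxo-4,5-dihydrofuran-2-yl]butyl (2Z)-4-[(tert-butyldimethylsilyl)oxy]-3-methylbut-2-enoate | O=C[C@]1(C)OC(=CC1=O)[C@@H](C)C[C@H](OC(=O)/C=C(/C)CO[Si](C)(C)C(C)(C)C)C2=C(Br)C(=O)OC2 | intermediate
22 | (1S,3S)-1-{4-bromo-5-[(tert-butyldimethylsilyl)oxy]furan-3-yl}-3-[(5S)-5-formyl-5-methyl-4-oxo-4,5-dihydrofuran-2-yl]butyl (2Z)-4-[(tert-butyldimethylsilyl)oxy]-3-methylbut-2-enoate | O=C[C@]1(C)OC(=CC1=O)[C@@H](C)C[C@H](OC(=O)/C=C(/C)CO[Si](C)(C)C(C)(C)C)c2coc(O[Si](C)(C)C(C)(C)C)c2Br | intermediate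
23 | (4S,8S,10S)-11-bromo-5-[(tert-butyldimethylsilyl)oxy]-8-{[(2Z)-4-[(tert-butyldimethylsilyl)oxy]-3-methylbut-2-enoyl]oxy}-1,4-epoxy-3-oxo-13-norgermacra-1,7(11)-dien-12,6-olide (C5/C6 epimers) | BrC1=C2C(C(O[Si](C)(C)C(C)(C)C)[C@]3(C)OC(=CC3=O)[C@@H](C)C[C@@H]2OC(=O)/C=C(/C)CO[Si](C)(C)C(C)(C)C)OC1=O | intermediate
24 | (4S,5E,8S,10S)-11-bromo-8-{[(2Z)-4-[(tert-butyldimethylsilyl)oxy]-3-methylbut-2-enoyl]oxy}-1,4-epoxy-3-oxo-13-norgermacra-1,5,7(11)-trien-12,6-olide | BrC1=C2/C(=C\[C@]3(C)OC(=CC3=O)[C@@H](C)C[C@@H]2OC(=O)/C=C(/C)CO[Si](C)(C)C(C)(C)C)OC1=O | intermediate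
25 | (4S,5E,8S,10S)-8-{[(2Z)-4-[(tert-butyldimethylsilyl)oxy]-3-methylbut-2-enoyl]oxy}-1,4-epoxy-13-hydroxy-3-oxogermacra-1,5,7(11)-trien-12,6-olide | OCC1=C2/C(=C\[C@]3(C)OC(=CC3=O)[C@@H](C)C[C@@H]2OC(=O)/C=C(/C)CO[Si](C)(C)C(C)(C)C)OC1=O | intermediate
26 | (4S,5E,8S,10S)-13-acetoxy-8-{[(2Z)-4-[(tert-butyldimethylsilyl)oxy]-3-methylbut-2-enoyl]oxy}-1,4-epoxy-3-oxogermacra-1,5,7(11)-trien-12,6-olide | CC(=O)OCC1=C2/C(=C\[C@]3(C)OC(=CC3=O)[C@@H](C)C[C@@H]2OC(=O)/C=C(/C)CO[Si](C)(C)C(C)(C)C)OC1=O | intermediate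
27 | (4S,5E,8S,10S)-13-acetoxy-8-{[(2Z)-4-hydroxy-3-methylbut-2-enoyl]oxy}-1,4-epoxy-3-oxogermacra-1,5,7(11)-trien-12,6-olide (CNP0269057.1) | CC(=O)OCC1=C2/C(=C\[C@]3(C)OC(=CC3=O)[C@@H](C)C[C@@H]2OC(=O)/C=C(/C)CO)OC1=O | target

**Totals**
Total step count: 13. Longest linear sequence: 12 (steps 1–7 and 9–13; step 8 is the side branch).

**Three steps most likely to fail**

Step 6 (the proposed new step). Two risks: an oxophilic, chelate-type acyclic α-ketol shift would deliver the alkenyl group to the opposite face of C4 and erode the ee (hence the soft, carbophilic gold catalyst), and the doubly activated tertiary carbinol may ionise. Fallback with known chemistry, setting out from 5 (as its acetylide 7) and coming back at 12: the quaternary carbinol is made first and the furanone is closed by the classical 5-endo cyclisation of a γ-hydroxy ynone. (R)-Lactic acid and pivalaldehyde (TsOH, pentane, water removal) give (2R,5R)-2-tert-butyl-5-methyl-1,3-dioxolan-4-one F1. Deprotonation with LiN(i-Pr)2 (THF, −78 °C) and aldol addition to 2-methylpropanal, anti to the tert-butyl group (self-regeneration of the stereocentre), gives (2R,5S)-2-tert-butyl-5-(1-hydroxy-2-methylpropyl)-5-methyl-1,3-dioxolan-4-one F2. Burgess dehydration gives (2R,5S)-2-tert-butyl-5-methyl-5-(2-methylprop-1-en-1-yl)-1,3-dioxolan-4-one F3. MeNH(OMe)·HCl/i-PrMgCl opens it to (2S)-2-hydroxy-N-methoxy-N,2,4-trimethylpent-3-enamide F4. Acetylide 7 (2.2 equiv) gives (3S,7S)-7-hydroxy-1,1-dimethoxy-3,7,9-trimethyldec-8-en-4-yn-6-one F5. Et2NH/EtOH (or AuCl3 cat.) closes this to 12, which is hydrolysed to 13 as in step 6.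

Step 11 (ring C closure). Risks: oligomerisation, ionisation of the C8 acyloxy group in the silyloxyfuran, soft enolisation towards C10, and C8 epimerisation by DBU. Fallback setting out from 12 and coming back at 23: the ring is closed at C7–C8 instead of C5–C6. Ozonolysis of 12 gives (2S)-5-[(2S)-4,4-dimethoxybutan-2-yl]-2-methyl-3-oxo-2,3-dihydrofuran-2-carbaldehyde F6. Compound 14 with TBSOTf/Et3N gives 3,4-dibromo-2-[(tert-butyldimethylsilyl)oxy]furan F7, which adds to F6 in an intermolecular vinylogous Mukaiyama aldol to give 3,4-dibromo-5-{[(tert-butyldimethylsilyl)oxy][(2S)-5-[(2S)-4,4-dimethoxybutan-2-yl]-2-methyl-3-oxo-2,3-dihydrofuran-2-yl]methyl}furan-2(5H)-one F8. Mild acid hydrolysis gives (3S)-3-{(5S)-5-[(3,4-dibromo-5-oxo-2,5-dihydrofuran-2-yl)(tert-butyldimethylsilyloxy)methyl]-5-methyl-4-oxo-4,5-dihydrofuran-2-yl}butanal F9. Nozaki–Hiyama–Kishi macrocyclisation (CrCl2, NiCl2 cat., DMSO/THF, high dilution) gives (4S,10S)-11-bromo-5-[(tert-butyldimethylsilyl)oxy]-1,4-epoxy-8-hydroxy-3-oxo-13-norgermacra-1,7(11)-dien-12,6-olide F10, with C8 set by the ring (the 8R epimer is separated or corrected by Mitsunobu inversion). Esterification with 19 as in step 9 gives 23, and DBU then gives 24.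

Step 7 (C7–C8 coupling and C8 configuration). Risks: the alkenyl bromide is less reactive than an iodide, and ligand control at C8 may be modest. Fallback setting out from 13 and 14 and coming back at 15: the stereocentre is set by ketone reduction instead of carbonyl addition. Ligand-free coupling (CrCl2, NiCl2 cat., DMF) gives the C8-epimeric 3-bromo-4-{(3S)-1-hydroxy-3-[(5S)-5-methyl-5-(2-methylprop-1-en-1-yl)-4-oxo-4,5-dihydrofuran-2-yl]butyl}furan-2(5H)-one F11. Dess–Martin oxidation gives 3-bromo-4-{(3S)-3-[(5S)-5-methyl-5-(2-methylprop-1-en-1-yl)-4-oxo-4,5-dihydrofuran-2-yl]butanoyl}furan-2(5H)-one F12. Corey–Bakshi–Shibata reduction ((R)-Me-CBS oxazaborolidine, BH3·SMe2, −40 °C; bromobutenolide as the large group) returns 15.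

**Further compounds**
F1 | step 6 | (2R,5R)-2-tert-butyl-5-methyl-1,3-dioxolan-4-one | C[C@H]1O[C@@H](C(C)(C)C)OC1=O
F2 | step 6 | (2R,5S)-2-tert-butyl-5-(1-hydroxy-2-methylpropyl)-5-methyl-1,3-dioxolan-4-one | C[C@@]1(C(O)C(C)C)O[C@@H](C(C)(C)C)OC1=O
F3 | step 6 | (2R,5S)-2-tert-butyl-5-methyl-5-(2-methylprop-1-en-1-yl)-1,3-dioxolan-4-one | C[C@@]1(C=C(C)C)O[C@@H](C(C)(C)C)OC1=O
F4 | step 6 | (2S)-2-hydroxy-N-methoxy-N,2,4-trimethylpent-3-enamide | CC(C)=C[C@](C)(O)C(=O)N(C)OC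
F5 | step 6 | (3S,7S)-7-hydroxy-1,1-dimethoxy-3,7,9-trimethyldec-8-en-4-yn-6-one | CC(C)=C[C@](C)(O)C(=O)C#C[C@@H](C)CC(OC)OC
F6 | step 11 | (2S)-5-[(2S)-4,4-dimethoxybutan-2-yl]-2-methyl-3-oxo-2,3-dihydrofuran-2-carbaldehyde | O=C[C@]1(C)OC(=CC1=O)[C@@H](C)CC(OC)OC
F7 | step 11 | 3,4-dibromo-2-[(tert-butyldimethylsilyl)oxy]furan | CC(C)(C)[Si](C)(C)Oc1occ(Br)c1Br
F8 | step 11 | 3,4-dibromo-5-{[(tert-butyldimethylsilyl)oxy][(2S)-5-[(2S)-4,4-dimethoxybutan-2-yl]-2-methyl-3-oxo-2,3-dihydrofuran-2-yl]methyl}furan-2(5H)-one | CC(C)(C)[Si](C)(C)OC(C1OC(=O)C(Br)=C1Br)[C@]2(C)OC(=CC2=O)[C@@H](C)CC(OC)OC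
F9 | step 11 | (3S)-3-{(5S)-5-[(3,4-dibromo-5-oxo-2,5-dihydrofuran-2-yl)(tert-butyldimethylsilyloxy)methyl]-5-methyl-4-oxo-4,5-dihydrofuran-2-yl}butanal | CC(C)(C)[Si](C)(C)OC(C1OC(=O)C(Br)=C1Br)[C@]2(C)OC(=CC2=O)[C@@H](C)CC=O
F10 | step 11 | (4S,10S)-11-bromo-5-[(tert-butyldimethylsilyl)oxy]-1,4-epoxy-8-hydroxy-3-oxo-13-norgermacra-1,7(11)-dien-12,6-olide (8S shown) | O=C1OC2C(O[Si](C)(C)C(C)(C)C)[C@]3(C)OC(=CC3=O)[C@@H](C)C[C@H](O)C2=C1Br
F11 | step 7 | 3-bromo-4-{(3S)-1-hydroxy-3-[(5S)-5-methyl-5-(2-methylprop-1-en-1-yl)-4-oxo-4,5-dihydrofuran-2-yl]butyl}furan-2(5H)-one (C1 epimers) | CC(C)=C[C@]1(C)OC(=CC1=O)[C@@H](C)CC(O)C2=C(Br)C(=O)OC2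
F12 | step 7 | 3-bromo-4-{(3S)-3-[(5S)-5-methyl-5-(2-methylprop-1-en-1-yl)-4-oxo-4,5-dihydrofuran-2-yl]butanoyl}furan-2(5H)-one | CC(C)=C[C@]1(C)OC(=CC1=O)[C@@H](C)CC(=O)C2=C(Br)C(=O)OC2
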